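The runs are simulated for an exercise, noise included.

1. The reading at 10 min is still to come from the violet flask, and the next run hangs on one question: does that flask still hold working catalyst?

in all of them: gas 200 mM (held)
- violet: starting material 1 M; free catalyst 2 mM; temperature 35 °C; the very flask that is asked about, followed so far
- red: starting material 1 M; free catalyst 2 mM; temperature 30 °C; run made earlier
- flask: starting material 1.0 M; free catalyst 2.0 mM; temperature 35 °C; time 10 min

| run | time / min | product / % | starting material / % |
|---|---|---|---|
| violet | 0.500 | 12.2 | 88.6 |
| violet | 1.00 | 22.7 | 77.2 |
| violet | 2.50 | 39.8 | 60.7 |
| violet | 6.00 | 47.6 | 52.8 |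
| red | 0.500 | 10.2 | 90.1 |
| red | 1.00 | 20.9 | 78.8 |
| red | 2.50 | 43.0 | 57.4 |
| red | 6.00 | 62.0 | 38.1 |

(scatter of a reading: 0.3 percentage points)

- Saturday's: at 10 min take out 90% of the product then present, then wait 5.0 min
- Thursday's: at 10 min add free catalyst, 100% of the amount charged, then wait 5.0 min
- Tuesday's: at 10 min raise the temperature by 10 K, then wait 5.0 min
- Friday's: change nothing and wait 5.0 min more

- product that was removed still counts
- at the start none of the gas is in solution
- additions bring no volume worth counting

1. product, in percent of the starting material first charged, at 10 min
2. the option that brings most further product ("none" if no option brings more than 2 percentage points) (Saturday's / Thursday's / Tuesday's / Friday's / none)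
3. product present, with what was taken out counted in, in percent of the starting material first charged, after Thursday's
4. product present, with what was taken out counted in, in percent of the starting material first charged, after Friday's

2. Work in logarithms. The violet run shows 0.277 decades at 6.00 min: call this the log reach, the powers of ten by which starting material has fallen. Its pace fell from 0.0867 min⁻¹ to 0.0173 min⁻¹, with 52.8% of the starting material still there and the gas held. So product at 10 min should stand just above 47.6%.

3. The stall in the violet run could be an equilibrium or lost catalyst (deactivation). An equilibrium would have to shift the ratio of product to starting material by at least 0.256 decades between 30 °C and 35 °C. That is steep, so this reckoning commits to lost catalyst.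

4. Taking the reaction as first order in starting material, with gas held, each equal dose of catalyst buys the same reach. Thursday's should then leave 27.9% and give 72.1% product, a gain of 25 percentage points, above the margin of 2 points. The other options add no catalyst, so the choice is Thursday's, and Friday's stays near the value at 10 min.

5. The forecast differs on the option and on Thursday's: 48.2% at 10 min, Saturday's as the best option, 48.2% after Thursday's, 48.2% after Friday's, since “More catalyst only gets to equilibrium faster”.

The flask gives 48.0%, and the best option is Thursday's, with 86.4% after Thursday's and 48.0% after Friday's. The reach chose rightly but undershot by 14 points.

    starting material + reagent + free catalyst → product + free catalyst, rate k1*[starting material]*[reagent]*[free catalyst]/(1 + ([starting material]/sat1)) (0.200 M, k = 110 M⁻² s⁻¹, Ea = 38.0 kJ mol⁻¹)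
    gas ⇌ reagent, rate k2*(csat - [reagent]) (kL = 0.140 s⁻¹)
    free catalyst → spent catalyst (k = 0.0120 s⁻¹, Ea = 90.0 kJ mol⁻¹)
    (constants at 35 °C)

In this flask free catalyst has a half-life of 0.96 min by its conversion into spent catalyst, and the conversion of starting material and reagent into product has done half of its turnover up to 10 min by 1.09 min, two times of one size. At 10.0 min the share that can still turn over is 0.0747%, with 52% of the starting material left. A neighbouring flask charged with 0.0080 M of free catalyst holds 4.00 charges, so the reach gives 1.11 decades and 7.77% left. Computed, it leaves 0.52%, with 99.5% product.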